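## Structural features

Piscisoflavone A is an isoflavone: benzo ring A is fused to the 4-pyranone ring C, and aryl ring B is attached to C3 through a single C3–C1' bond. Ring A carries one hydroxyl, at C7. Ring B is pentasubstituted, with 2'-OH, 3'-prenyl, 4'-OH and 5'-OMe in an unbroken row and a lone hydrogen at C6'. The molecule has no stereocentre, so none stand next to each other; the only stereochemical element on the way is the geometry of the enol that supplies C2 and C3. The fragile groups are the prenyl double bond (acid cyclises it onto either neighbouring phenol to a chroman; it also rules out hydrogenolysis and late electrophilic halogenation), the electron-rich free phenols (oxidation) and C2 of the pyranone (hard nucleophiles, ring opening in strong base). The real difficulty is ring B: a carbon substituent must sit between two oxygens, one oxygen of three must stay a methyl ether, and this crowded aryl must be bonded to C3 of a chromone oxygenated at C7 only. The key step uses the fact that O1 and the C4 carbonyl sit on the neighbouring ring-A carbons C8a and C4a, the pattern left when an oxygen nucleophile and a tethered acyl electrophile add across an aryne. C5, the other neighbour of C4a, is unsubstituted in the target and can hold a removable bromine that steers the addition.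

## Logic of the disconnections

**24 from 23.** The three O–CH2 acetal bonds at O7, O2' and O4' are cut. Acetal ethers direct the lithiations, survive fluoride, zinc enolates and formate, and leave all three oxygens in one operation. The gain is that the only methyl ether ever present is the natural 5'-OMe. The demand is an acid treatment too mild to protonate the prenyl alkene beside the freed 2'- and 4'-hydroxyls.

**23 from 22.** C5–H is exchanged for C5–Br. The halogen adds nothing to the skeleton; it makes the two ends of the aryne in the next disconnection different. The forward step must reduce an aryl bromide without touching the prenyl alkene or C2=C3, which excludes H2 and points to a formate-driven hydrodehalogenation.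

**22 from 6 and 19.** O1–C8a and C4–C4a are cut, the two bonds tying ring A to ring C. They end on neighbouring carbons, so ring A can be an aryne, and O1 with C2–C3–C4 a β-hydroxyacrylate ester. This is the largest simplification: the target falls into a four-substituent benzene and an open-chain enol holding all of ring B, and ring C is carried through no earlier step. The forward step must add oxygen, not carbon, to the aryne carbon remote from bromine, and must close onto the ester before the aryl anion is protonated.

**19 from 16 and 17.** The C3–C2 bond (α-carbon to formyl carbon) is cut, a crossed Claisen disconnection to an arylacetate and a one-carbon ester. The demand is only that the enol be released from its salt without acid that harms the acetals.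

**16 from 13 and 14.** The C1'–CH2 bond is cut between an aryl halide and a two-carbon ester enolate. Cutting here avoids an aldehyde or benzylic halide on this electron-rich ring and a multi-step homologation. The forward step needs a neutral zinc enolate and a catalyst able to insert into a hindered, electron-rich carbon–iodine bond.

**13 from 11.** The carbon–iodine bond at C1' is cut. Iodine is introduced through lithiation because electrophilic halogenation would also attack the prenyl alkene. The demand is site selectivity: the O2' acetal must direct the base to C1' in preference to C6' (beside the methoxy group) and to the benzylic–allylic CH2.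

**11 from 8 and 9.** The C3'–CH2 bond of the prenyl group is cut. C3' lies between two acetal oxygens and is the most acidic C–H of the ring, so the substituent hardest to place by electrophilic chemistry becomes the easiest by metalation. The forward step must alkylate at the primary carbon of 9 (SN2, not SN2'), which copper secures.

**8 from 7.** Two O–CH2 bonds are cut. 7 already has the oxygen pattern of ring B with the methyl ether in place, so no selective methylation or demethylation is needed.

**6 from 3.** The C–Si and O–S bonds are cut. Silicon passes from oxygen to carbon at the site of one bromine and the phenol oxygen becomes the leaving group. The demand is that only one of the two equivalent bromines undergoes exchange.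

**3 from 2, and 2 from 1.** The two C–Br bonds beside the free hydroxyl are cut, then one O–CH2 bond. 2 is symmetric about its O···O axis, so double ortho-bromination raises no regiochemical question, and the two bromines later take different roles (silicon site and control element). The only demand is mono-protection of a symmetric diol, met statistically with the diol in excess.

## Other disconnections considered

**Alternative 1:** The cut runs through ring B. C3'–C4' and C4'–C5' are broken and C4' is removed as carbon monoxide, leaving the open-chain acetoxy enyne A2.
- Forward key step: [Rh(CO)2Cl]2 under CO would shift the acetate from C1' to C2', insert CO between the alkyne terminus C3' and the enol-ether terminus C5', and after 6π closure and tautomerisation give the resorcinol monoacetate A1, a deoxybenzoin.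
- In its favour: every substituent of ring B is fixed by the connectivity of a chain, so no aromatic metalation has to be regioselective, and the 2'- and 4'-oxygens emerge differentiated. The reaction class (carbonylative benzannulation of 3-acyloxy-1,4-enynes) is established, which the chosen ring closure is not. On precedent and on regiochemical certainty for ring B the alternative is the better.
- Against it here: A2 is a tertiary propargylic acetate β to an aryl ketone (loss of acetic acid by E1cB), with a skipped enyne methylene (isomerisation to an allene) and an enol ether. Its assembly needs an acetylide to add to an enolisable 1,3-dicarbonyl-type enone, and the prenyl alkene is a second π-partner for the metal. A1 still lacks C2 and ring C, so one ring-A acetal must be removed selectively, the new 4'-phenol protected, one carbon inserted, and acetate and acetals removed.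
- Comparison: structurally it solves ring B by construction where the chosen plan relies on two directed lithiations. Mechanistically it is catalytic and precedented but stretched by this substrate. In step economy it should be longer by several steps, because ring C and the protecting-group corrections follow the key step.

**Alternative 2:** The cut is the C3–C4 bond, which opens ring C to the keto aldehyde A4, in which the ring-A aldehyde and the ring-B ketone are joined through the O1–C2 ether.
- Forward key step: a triazolium-derived N-heterocyclic carbene would turn the aldehyde carbon into an acyl-anion equivalent that adds to the ketone and gives the racemic tertiary ketol A3. Loss of water across C2–C3 would then lead to 23 and the common last step.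
- In its favour: the intramolecular aldehyde–ketone benzoin to 3-hydroxychroman-4-ones is a known, metal-free, catalytic reaction. Ring A arrives with its C7 oxygen, and no aryne, no bromine control element and no reduction step are needed. On precedent of the key reaction and on atom economy it is the better; on step count it is the equal, possibly one step shorter.
- Against it here: the acceptor is an electron-rich aryl ketone flanked by an ortho acetal, a poor electrophile for a reversible addition. The haloacetyl unit on ring B cannot come from halogenation beside a ketone in the presence of the prenyl group and a trioxygenated ring, so it would have to be introduced through 12. The stereocentre that is built must be destroyed again by dehydration of a tertiary α-ketol, which needs acid or sulfonylation and elimination, the conditions the acetals and the prenyl group tolerate least.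
- Comparison: the chosen plan reaches the chromone oxidation level in the ring-forming step itself and asks nothing of a hindered carbonyl, at the price of an unprecedented annulation and a bromine that must be removed.

**Alternative 3:** Three bonds of ring B are cut, C5'–C6', C1'–C2' and C2'–C3', which returns the alkynyl chromone A6, the alkenyl(methoxy)carbene complex A7 and one CO ligand as C2'.
- Forward key step: heating A7 with A6 would give, by alkyne insertion, CO insertion and electrocyclisation, the phenol A5 (first as its Cr(CO)3 complex), from which two acetals are then removed.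
- In its favour: the chromone exists before ring B, the union is fully convergent, and the terminal alkyne places the chromone next to the new hydroxyl. The 5'-methoxy group comes from the carbene, so the three oxygens of ring B are differentiated without protecting-group logic. On convergence and on this differentiation it is the better, and the step count is about equal.
- Against it here: chromium is used stoichiometrically (A7 derives from Cr(CO)6). A7 is an α-oxygenated alkenyl carbene with a skipped diene side chain; its vinyl-lithium precursor is not trivial, and the pendant prenyl alkene can be cyclopropanated by the carbene or trapped by the vinylketene. A6 is an electron-poor, ynone-like alkyne and a Michael acceptor, the class for which benzannulation competes worst with cyclobutenone, indene and furan formation. The para-methoxyphenol formed is easily oxidised to a quinone during decomplexation.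
- Comparison: both plans rest on one ambitious ring-forming step. The alternative has the precedent of a named reaction; the chosen plan has simpler precursors and avoids stoichiometric chromium.

Key step: step 9

Remark: 4-methoxybenzene-1,3-diol (7) is assumed to be a catalogue compound; it already has the oxygen pattern of ring B and a free carbon where the acetate chain is needed, which removes an aldehyde homologation, and the atom mapping of 6, 19 and 22 onto the target was rechecked and needs no correction.

## Route

Step 1
Reactants: 1 hydroquinone (benzene-1,4-diol)
Product: 2 4-(methoxymethoxy)phenol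
Conditions: 1 (2 equiv), MOMCl (1 equiv), K2CO3 (1 equiv), acetone, 0 °C → rt
Reagents that add atoms: chloromethyl methyl ether, COCCl
Why: Williamson-type acetal ether formation on one of two equivalent phenols; the excess of diol and a single equivalent of electrophile hold bis-alkylation down, and unreacted 1 is removed by aqueous extraction.

Step 2
Reactants: 2 4-(methoxymethoxy)phenol
Product: 3 2,6-dibromo-4-(methoxymethoxy)phenol
Conditions: NBS (2.0 equiv), i-Pr2NH (10 mol%), CH2Cl2, 0 °C → rt
Reagents that add atoms: N-bromosuccinimide, O=C1CCC(=O)N1Br
Why: Amine-mediated ortho-bromination of a phenol (electrophilic aromatic substitution): the free hydroxyl is the stronger activator and the hydrogen-bonded N-bromoamine delivers both bromines beside it, the para position being blocked. The buffered, non-acidic medium leaves the acetal intact.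

Step 3
Reactants: 3 2,6-dibromo-4-(methoxymethoxy)phenol
Product: 6 2-bromo-4-(methoxymethoxy)-6-(trimethylsilyl)phenyl trifluoromethanesulfonate, via trimethylsilyl ether 4 (not isolated), via lithium phenoxide 5 (not isolated)
Conditions: HMDS (1.0 equiv), THF, 65 °C, then evaporation; n-BuLi (1.05 equiv), THF, −78 °C; Tf2O (1.2 equiv), −78 → 0 °C
Reagents that add atoms: hexamethyldisilazane, C[Si](C)(C)N[Si](C)(C)C; trifluoromethanesulfonic anhydride, O=S(=O)(OS(=O)(=O)C(F)(F)F)C(F)(F)F
Why: O-silylation, bromine–lithium exchange, 1,3 O→C silyl shift (retro-Brook rearrangement) and triflation of the resulting phenoxide, the standard entry to ortho-silylaryl triflates. Exchange at −78 °C outruns lithiation beside the acetal, and the phenoxide formed after the shift deactivates the second bromine towards further exchange.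

Step 4
Reactants: 7 4-methoxybenzene-1,3-diol
Product: 8 1-methoxy-2,4-bis(methoxymethoxy)benzene
Conditions: MOMCl (2.5 equiv), i-Pr2NEt (3 equiv), CH2Cl2, 0 °C → rt
Reagents that add atoms: chloromethyl methyl ether, COCCl
Why: Double acetal ether formation under amine base; both phenols react and the methyl ether is untouched, so the three ring-B oxygens are differentiated from the first step.

Step 5
Reactants: 8 1-methoxy-2,4-bis(methoxymethoxy)benzene; 9 prenyl bromide (1-bromo-3-methylbut-2-ene)
Product: 11 1-methoxy-2,4-bis(methoxymethoxy)-3-(3-methylbut-2-en-1-yl)benzene, via aryllithium 10 (not isolated)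
Conditions: n-BuLi (1.1 equiv), THF, 0 °C, 1 h; CuI (0.2 equiv), −40 °C; 9 (1.3 equiv), −40 °C → rt
Reagents that add atoms: none
Why: Directed ortho-metalation at the C–H flanked by two chelating acetal oxygens, the most acidic site of the ring, followed by copper-catalysed allylic substitution. The primary carbon of 9 is attacked, giving the linear prenyl arene.

Step 6
Reactants: 11 1-methoxy-2,4-bis(methoxymethoxy)-3-(3-methylbut-2-en-1-yl)benzene
Product: 13 1-iodo-5-methoxy-2,4-bis(methoxymethoxy)-3-(3-methylbut-2-en-1-yl)benzene, via aryllithium 12 (not isolated)
Conditions: n-BuLi (1.2 equiv), TMEDA (1.2 equiv), THF, −20 → 0 °C, 1 h; I2 (1.25 equiv) in THF, −78 °C; aq. Na2S2O3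
Reagents that add atoms: iodine, [I][I]
Why: Second directed ortho-metalation and iodinolysis: the acetal oxygen is a stronger directing group than methoxy, so lithium should enter beside O2' and not beside the methyl ether. Quenching the aryllithium with iodine at −78 °C is far faster than any addition of iodine to the prenyl alkene.

Step 7
Reactants: 13 1-iodo-5-methoxy-2,4-bis(methoxymethoxy)-3-(3-methylbut-2-en-1-yl)benzene; 14 methyl bromoacetate
Product: 16 methyl 2-[5-methoxy-2,4-bis(methoxymethoxy)-3-(3-methylbut-2-en-1-yl)phenyl]acetate, via bromozinc ester enolate 15 (not isolated)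
Conditions: Zn (TMSCl-activated, 2 equiv), 14 (1.5 equiv), THF, 40 °C; then 13, Pd2(dba)3 (2.5 mol%), XPhos (10 mol%), THF, 65 °C
Reagents that add atoms: none
Why: Negishi-type cross-coupling of an aryl iodide with a Reformatsky reagent (α-arylation of a zinc ester enolate). The neutral zinc enolate does not self-condense and tolerates acetals and the alkene, and the bulky electron-rich phosphine supports oxidative addition to the hindered, electron-rich carbon–iodine bond.

Step 8
Reactants: 16 methyl 2-[5-methoxy-2,4-bis(methoxymethoxy)-3-(3-methylbut-2-en-1-yl)phenyl]acetate; 17 methyl formate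
Product: 19 methyl (Z)-3-hydroxy-2-[5-methoxy-2,4-bis(methoxymethoxy)-3-(3-methylbut-2-en-1-yl)phenyl]prop-2-enoate, via sodium enolate 18 (not isolated)
Conditions: NaH (2.5 equiv), 17 (10 equiv), MeOH (cat.), THF, 0 °C → rt; AcOH to pH 6, 0 °C
Reagents that add atoms: none
Why: Crossed Claisen condensation (formylation) of an arylacetate with a non-enolisable formate, driven by formation of the stabilised enolate. Acidification to pH 6 in the cold returns the hydrogen-bonded Z enol without cleaving the acetals; the crude enol is used directly.

Step 9
Reactants: 6 2-bromo-4-(methoxymethoxy)-6-(trimethylsilyl)phenyl trifluoromethanesulfonate; 19 methyl (Z)-3-hydroxy-2-[5-methoxy-2,4-bis(methoxymethoxy)-3-(3-methylbut-2-en-1-yl)phenyl]prop-2-enoate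
Product: 22 5-bromo-3-[5-methoxy-2,4-bis(methoxymethoxy)-3-(3-methylbut-2-en-1-yl)phenyl]-7-(methoxymethoxy)-4H-chromen-4-one, via cesium enolate 20 (not isolated), via aryne 21 (not isolated)
Conditions: 19, Cs2CO3 (1.1 equiv), THF, rt, 20 min; then 6 (1.5 equiv), CsF (4 equiv), THF, 65 °C
Reagents that add atoms: none
Why: Proposed new method: fluoride desilylates 6 and loss of triflate gives aryne 21; the oxygen of cesium enolate 20 adds to the aryne carbon remote from bromine (the future C8a), the aryl anion formed at C4a lies cis to the ester across the Z enol ether and attacks the ester carbonyl, and loss of methoxide (which is protonated by hydrogen carbonate, returning Cs2CO3) gives the pyranone. The closest known reaction type is the aryne annulation of methyl salicylates to xanthones by O-arylation and intramolecular acyl substitution; 19 is the vinylogous counterpart, its enol C=C standing in for the salicylate benzene ring. Ring C closes in the 6-exo-trig mode, the carbanion attacking an exocyclic C=O. No stereocentre is formed, and three selectivities are needed. Regiochemistry of addition: the bromine beside the triple bond polarises and distorts it so that the nucleophile attacks the distal carbon and the charge develops next to the halogen, while the remote acetal oxygen has only a weak opposing influence. O- versus C-arylation: the carbon terminus of 20 would become quaternary and is shielded by the ortho-substituted ring B, which disfavours the C–C insertion path of simple β-keto esters. Ring closure versus proton quench: the enol is deprotonated beforehand and THF replaces acetonitrile, so no acidic O–H or C–H is present when the aryl anion forms, and cesium chelation between the two oxygens holds the enolate in the U shape that leads to the Z enol ether.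

Step 10
Reactants: 22 5-bromo-3-[5-methoxy-2,4-bis(methoxymethoxy)-3-(3-methylbut-2-en-1-yl)phenyl]-7-(methoxymethoxy)-4H-chromen-4-one
Product: 23 3-[5-methoxy-2,4-bis(methoxymethoxy)-3-(3-methylbut-2-en-1-yl)phenyl]-7-(methoxymethoxy)-4H-chromen-4-one
Conditions: Pd(PPh3)4 (5 mol%), HCO2Na (3 equiv), DMF, 90 °C
Reagents that add atoms: none
Why: Hydrodehalogenation with Pd(PPh3)4 (zerovalent palladium) and formate as hydride donor: oxidative addition to the C5–Br bond activated by the peri carbonyl, formate exchange, decarboxylation and reductive elimination. No H2 is present, so the prenyl alkene and C2=C3 should stay untouched.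

Step 11
Reactants: 23 3-[5-methoxy-2,4-bis(methoxymethoxy)-3-(3-methylbut-2-en-1-yl)phenyl]-7-(methoxymethoxy)-4H-chromen-4-one
Product: 24 piscisoflavone A, 3-[2,4-dihydroxy-5-methoxy-3-(3-methylbut-2-en-1-yl)phenyl]-7-hydroxy-4H-chromen-4-one
Conditions: 3 M aq. HCl, MeOH/THF, 45 °C
Reagents that add atoms: none
Why: Acid-catalysed transacetalisation of the three aryl acetal ethers to methanol. Aryl acetals cleave under milder acid than is needed to protonate a trisubstituted alkene, so moderate temperature and early quenching should release the three phenols with the prenyl group intact.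

## Compound list

1 | hydroquinone (benzene-1,4-diol) | Oc1ccc(O)cc1 | starting material
2 | 4-(methoxymethoxy)phenol | COCOc1ccc(O)cc1 | intermediate
3 | 2,6-dibromo-4-(methoxymethoxy)phenol | COCOc1cc(Br)c(O)c(Br)c1 | intermediate
4 | [2,6-dibromo-4-(methoxymethoxy)phenoxy]trimethylsilane | COCOc1cc(Br)c(O[Si](C)(C)C)c(Br)c1 | intermediate
5 | lithium 2-bromo-4-(methoxymethoxy)-6-(trimethylsilyl)phenolate | COCOc1cc(Br)c([O-])c([Si](C)(C)C)c1.[Li+] | intermediate
6 | 2-bromo-4-(methoxymethoxy)-6-(trimethylsilyl)phenyl trifluoromethanesulfonate | COCOc1cc(Br)c(OS(=O)(=O)C(F)(F)F)c([Si](C)(C)C)c1 | intermediate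
7 | 4-methoxybenzene-1,3-diol | COc1ccc(O)cc1O | starting material
8 | 1-methoxy-2,4-bis(methoxymethoxy)benzene | COCOc1ccc(OC)c(OCOC)c1 | intermediate
9 | prenyl bromide (1-bromo-3-methylbut-2-ene) | CC(C)=CCBr | starting material
10 | [3-methoxy-2,6-bis(methoxymethoxy)phenyl]lithium | [Li]c1c(OCOC)ccc(OC)c1OCOC | intermediate
11 | 1-methoxy-2,4-bis(methoxymethoxy)-3-(3-methylbut-2-en-1-yl)benzene | COCOc1ccc(OC)c(OCOC)c1CC=C(C)C | intermediate
12 | [5-methoxy-2,4-bis(methoxymethoxy)-3-(3-methylbut-2-en-1-yl)phenyl]lithium | [Li]c1cc(OC)c(OCOC)c(CC=C(C)C)c1OCOC | intermediate
13 | 1-iodo-5-methoxy-2,4-bis(methoxymethoxy)-3-(3-methylbut-2-en-1-yl)benzene | COCOc1c(I)cc(OC)c(OCOC)c1CC=C(C)C | intermediate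
14 | methyl bromoacetate | COC(=O)CBr | starting material
15 | bromo(2-methoxy-2-oxoethyl)zinc | COC(=O)C[Zn]Br | intermediate
16 | methyl 2-[5-methoxy-2,4-bis(methoxymethoxy)-3-(3-methylbut-2-en-1-yl)phenyl]acetate | COC(=O)Cc1cc(OC)c(OCOC)c(CC=C(C)C)c1OCOC | intermediate
17 | methyl formate | COC=O | starting material
18 | sodium (Z)-3-methoxy-2-[5-methoxy-2,4-bis(methoxymethoxy)-3-(3-methylbut-2-en-1-yl)phenyl]-3-oxoprop-1-en-1-olate | COC(=O)/C(=C\[O-])c1cc(OC)c(OCOC)c(CC=C(C)C)c1OCOC.[Na+] | intermediate
19 | methyl (Z)-3-hydroxy-2-[5-methoxy-2,4-bis(methoxymethoxy)-3-(3-methylbut-2-en-1-yl)phenyl]prop-2-enoate | COC(=O)/C(=C\O)c1cc(OC)c(OCOC)c(CC=C(C)C)c1OCOC | intermediate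
20 | cesium (Z)-3-methoxy-2-[5-methoxy-2,4-bis(methoxymethoxy)-3-(3-methylbut-2-en-1-yl)phenyl]-3-oxoprop-1-en-1-olate | COC(=O)/C(=C\[O-])c1cc(OC)c(OCOC)c(CC=C(C)C)c1OCOC.[Cs+] | intermediate
21 | 3-bromo-5-(methoxymethoxy)benzyne | COCOC1=CC#CC(Br)=C1 | intermediate
22 | 5-bromo-3-[5-methoxy-2,4-bis(methoxymethoxy)-3-(3-methylbut-2-en-1-yl)phenyl]-7-(methoxymethoxy)-4H-chromen-4-one | COCOc1cc(Br)c2c(=O)c(-c3cc(OC)c(OCOC)c(CC=C(C)C)c3OCOC)coc2c1 | intermediate
23 | 3-[5-methoxy-2,4-bis(methoxymethoxy)-3-(3-methylbut-2-en-1-yl)phenyl]-7-(methoxymethoxy)-4H-chromen-4-one | COCOc1ccc2c(=O)c(-c3cc(OC)c(OCOC)c(CC=C(C)C)c3OCOC)coc2c1 | intermediate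
24 | piscisoflavone A, 3-[2,4-dihydroxy-5-methoxy-3-(3-methylbut-2-en-1-yl)phenyl]-7-hydroxy-4H-chromen-4-one | COc1cc(-c2coc3cc(O)ccc3c2=O)c(O)c(CC=C(C)C)c1O | target

## Step count and least certain steps

Total step count: 11. Longest linear sequence: 8 steps (7 to 24, steps 4 to 11); the ring-A branch from 1 to 6 is 3 steps and joins at step 9.

**Step 9 (key step, proposed new method).**
- What may go wrong: protonation of the aryl anion before it reaches the ester, which would leave an open aryl enol ether; carbon-arylation of the enolate followed by C–C insertion; an ene reaction of the aryne with the prenyl alkene; partial loss of regiocontrol, since bromine directs less strongly than lighter halogens.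
- Fallback (known chemistry, sets out from 13, returns at 23): a Suzuki–Miyaura isoflavone synthesis. Iodine–magnesium exchange on 13 (i-PrMgCl·LiCl, THF, −20 °C) and trapping with 2-isopropoxy-4,4,5,5-tetramethyl-1,3,2-dioxaborolane would give the pinacol boronate 2-[5-methoxy-2,4-bis(methoxymethoxy)-3-(3-methylbut-2-en-1-yl)phenyl]-4,4,5,5-tetramethyl-1,3,2-dioxaborolane F1. In parallel, commercial 1-(2,4-dihydroxyphenyl)ethanone F2 would be protected at the non-chelated 4-hydroxyl (MOMCl, K2CO3, acetone) to 1-[2-hydroxy-4-(methoxymethoxy)phenyl]ethanone F3. F3 would be condensed with N,N-dimethylformamide dimethyl acetal to the enaminone (E)-3-(dimethylamino)-1-[2-hydroxy-4-(methoxymethoxy)phenyl]prop-2-en-1-one F4, and F4 cyclised with iodine to 3-iodo-7-(methoxymethoxy)chromen-4-one F5. Coupling of F1 with F5 (Pd(dppf)Cl2, K2CO3, dioxane/water, 80 °C) should give 23, from which step 11 follows.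

**Step 6.**
- What may go wrong: loss of site selectivity in the lithiation, with metalation beside the methoxy group at C6' or at the benzylic–allylic CH2 of the prenyl group, because only one acetal directs and TMEDA-activated n-BuLi is a strong base.
- Fallback (sets out from 7, returns at 16): halogen and prenyl are introduced by phenol chemistry. Bromination of 7 (NBS, MeCN, 0 °C) at the position ortho and para to the two hydroxyls would give 4-bromo-6-methoxybenzene-1,3-diol F6. C-alkylation of its phenolate with 9 in aqueous KOH, possible only at the carbon between the hydroxyls, would give 4-bromo-6-methoxy-2-(3-methylbut-2-en-1-yl)benzene-1,3-diol F7. Protection (MOMCl, i-Pr2NEt) would give 1-bromo-5-methoxy-2,4-bis(methoxymethoxy)-3-(3-methylbut-2-en-1-yl)benzene F8, which replaces 13 in step 7 and leads to 16.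

**Step 7.**
- What may go wrong: slow oxidative addition or transmetalation at the hindered, electron-rich aryl iodide, so that reduction of the carbon–iodine bond or self-condensation of the zinc enolate competes.
- Fallback (sets out from 13, returns at 16): a softer carbon nucleophile and a different metal. Arylation of dimethyl malonate with 13 (CuI 10 mol%, 2-picolinic acid, Cs2CO3, dioxane, 70 °C) would give dimethyl 2-[5-methoxy-2,4-bis(methoxymethoxy)-3-(3-methylbut-2-en-1-yl)phenyl]propanedioate F9. Krapcho dealkoxycarbonylation of F9 (LiCl, wet DMSO, 140 °C) would give 16.

**Step 11.**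
- What may go wrong: acid-induced cyclisation of the prenyl group onto the freed 2'- or 4'-hydroxyl (chroman formation) while the last acetal is still being cleaved.
- Fallback (sets out from 23, returns at 24): the acetals are exchanged for silyl ethers under buffered, non-protic conditions, so no proton is available for the alkene. TMSOTf with 2,2'-bipyridyl (CH2Cl2, 0 °C) would give 3-[5-methoxy-3-(3-methylbut-2-en-1-yl)-2,4-bis(trimethylsilyloxy)phenyl]-7-(trimethylsilyloxy)chromen-4-one F10, whose aryl silyl ethers are hydrolysed by water at neutral pH to 24.

## Further compounds

F1 | step 9 | 2-[5-methoxy-2,4-bis(methoxymethoxy)-3-(3-methylbut-2-en-1-yl)phenyl]-4,4,5,5-tetramethyl-1,3,2-dioxaborolane | COCOc1c(B2OC(C)(C)C(C)(C)O2)cc(OC)c(OCOC)c1CC=C(C)C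
F2 | step 9 | 1-(2,4-dihydroxyphenyl)ethanone | CC(=O)c1ccc(O)cc1O
F3 | step 9 | 1-[2-hydroxy-4-(methoxymethoxy)phenyl]ethanone | COCOc1ccc(C(C)=O)c(O)c1
F4 | step 9 | (E)-3-(dimethylamino)-1-[2-hydroxy-4-(methoxymethoxy)phenyl]prop-2-en-1-one | COCOc1ccc(C(=O)/C=C/N(C)C)c(O)c1
F5 | step 9 | 3-iodo-7-(methoxymethoxy)chromen-4-one | COCOc1ccc2c(=O)c(I)coc2c1
F6 | step 6 | 4-bromo-6-methoxybenzene-1,3-diol | COc1cc(Br)c(O)cc1O
F7 | step 6 | 4-bromo-6-methoxy-2-(3-methylbut-2-en-1-yl)benzene-1,3-diol | COc1cc(Br)c(O)c(CC=C(C)C)c1O
F8 | step 6 | 1-bromo-5-methoxy-2,4-bis(methoxymethoxy)-3-(3-methylbut-2-en-1-yl)benzene | COCOc1c(Br)cc(OC)c(OCOC)c1CC=C(C)C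
F9 | step 7 | dimethyl 2-[5-methoxy-2,4-bis(methoxymethoxy)-3-(3-methylbut-2-en-1-yl)phenyl]propanedioate | COC(=O)C(C(=O)OC)c1cc(OC)c(OCOC)c(CC=C(C)C)c1OCOC
F10 | step 11 | 3-[5-methoxy-3-(3-methylbut-2-en-1-yl)-2,4-bis(trimethylsilyloxy)phenyl]-7-(trimethylsilyloxy)chromen-4-one | COc1cc(-c2coc3cc(O[Si](C)(C)C)ccc3c2=O)c(O[Si](C)(C)C)c(CC=C(C)C)c1O[Si](C)(C)C
A1 | alternative 1 | 6-{2-[2,4-bis(methoxymethoxy)phenyl]-2-oxoethyl}-3-hydroxy-4-methoxy-2-(3-methylbut-2-en-1-yl)phenyl acetate | COCOc1ccc(C(=O)Cc2cc(OC)c(O)c(CC=C(C)C)c2OC(C)=O)c(OCOC)c1
A2 | alternative 1 | racemic 1-[2,4-bis(methoxymethoxy)phenyl]-3-[(E)-2-methoxyethenyl]-8-methyl-1-oxonon-7-en-4-yn-3-yl acetate | COCOc1ccc(C(=O)CC(OC(C)=O)(/C=C/OC)C#CCC=C(C)C)c(OCOC)c1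
A3 | alternative 2 | racemic 3-hydroxy-3-[5-methoxy-2,4-bis(methoxymethoxy)-3-(3-methylbut-2-en-1-yl)phenyl]-7-(methoxymethoxy)chroman-4-one | COCOc1ccc2C(=O)C(O)(c3cc(OC)c(OCOC)c(CC=C(C)C)c3OCOC)COc2c1
A4 | alternative 2 | 2-{2-[5-methoxy-2,4-bis(methoxymethoxy)-3-(3-methylbut-2-en-1-yl)phenyl]-2-oxoethoxy}-4-(methoxymethoxy)benzaldehyde | COCOc1ccc(C=O)c(OCC(=O)c2cc(OC)c(OCOC)c(CC=C(C)C)c2OCOC)c1
A5 | alternative 3 | 3-[2-hydroxy-5-methoxy-4-(methoxymethoxy)-3-(3-methylbut-2-en-1-yl)phenyl]-7-(methoxymethoxy)chromen-4-one | COCOc1ccc2c(=O)c(-c3cc(OC)c(OCOC)c(CC=C(C)C)c3O)coc2c1
A6 | alternative 3 | 3-ethynyl-7-(methoxymethoxy)chromen-4-one | C#Cc1coc2cc(OCOC)ccc2c1=O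
A7 | alternative 3 | pentacarbonyl[(2Z)-1-methoxy-2-(methoxymethoxy)-6-methylhepta-2,5-dien-1-ylidene]chromium | COC(=[Cr](=C=O)(=C=O)(=C=O)(=C=O)=C=O)/C(OCOC)=C/CC=C(C)C
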